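Remark (on the chemistry): the sense of induction of BINAP in the ring-opening step cannot be derived with certainty. The ligand enantiomer is chosen so that it directs cleavage of the pro-S ring bond of 6.

## Structural features

Wailupemycin F is a 3,4-dihydronaphthalen-1(2H)-one in which ring A (C1 ketone, C2 methylene, C3 carbinol, C4 methylene) is fused through C4a–C8a to a pentasubstituted benzene, ring B. Ring B carries a phenol at C8 (peri to the C1 carbonyl and hydrogen-bonded to it), a lone hydrogen at C7, a phenyl group at C6 and, at C5, a 4-hydroxy-2H-pyran-2-one joined through its C6 carbon. The only stereocentre is C3 (S); it stands between two methylenes with no neighbouring stereocentre, so it cannot be set by relay from an existing centre. The β-hydroxy ketone of ring A is the fragile element: loss of water under acid or base gives an enone that tautomerises to a 1-naphthol and erases C3 for good, and every β-alkoxy precursor shares this weakness. The 4-hydroxypyranone is a vinylogous acid, nucleophilic at its C3 and an electrophilic lactone, and has to stay masked until the end; its bond to C5 is flanked by the C6 phenyl group and the C4 methylene and is therefore hindered. The real difficulty is to create the isolated C3 centre as one enantiomer while ring A is built on an arene whose five substituents must be placed without ambiguity. The route exploits the fact that C1, C2, C3 and C4 with the C3 oxygen are the four carbons of a 3-oxygenated cyclobutanol attached to C8a: in that ring the bonds C1–C2 and C1–C4 are enantiotopic, and moving C4 from C1 to C4a closes ring A and turns prochiral C3 into the stereocentre.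

## Logic of the disconnections

16 to 15. The last cut removes nothing from the skeleton: the O–benzyl bonds at the C3 oxygen and at the pyranone O4 and the O–methyl bond at the C8 oxygen are broken. The reason is that the β-hydroxy ketone and the acidic pyranone should appear only in the final operation. The forward step must remove all three groups in one Lewis-acid treatment at or below 0 °C without touching the C3–O bond. For that reason the pyranone oxygen carries benzyl and not methyl, and the C8 methyl ether is relied on to chelate boron with the C1 carbonyl.

15 to 9 and 14. The C5–C6' bond between ring B and the pyranone is cut. It is the only bond that joins two ring systems that can be made separately, so the cut makes the route convergent and lets the heterocycle arrive complete. The forward step is a Suzuki–Miyaura coupling of a boronate with two ortho substituents and a chloropyranone that behaves as a vinylogous acid chloride, so it needs a hindered-coupling ligand and a mild base.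

9 to 8 to 7. The C5–B bond and then the C5–Br bond are cut. C5 is para to the C8 methoxy group and meta to the C1 acyl group, so an electrophile should go there. The gain is a tetralone with no C5 substituent, which means the arene of the key step needs only one halogen. The forward steps demand para selectivity over C7, no bromination next to the ketone, and borylation of a hindered bromide under a base too weak to enolise the ketone.

7 to 6. The C4–C4a bond is cut and C4 is joined again to C1, which turns the C1 carbonyl back into a carbinol. The chiral tetralone becomes an achiral cyclobutanol with a mirror plane, whose only stereochemical question is cis or trans, and bromine marks C4a. The forward step must cleave one of two enantiotopic C–C bonds under the control of a chiral ligand on palladium, close the six-membered ring by C(sp3)–C(sp2) reductive elimination faster than β-hydride or β-alkoxide loss, and use a base mild enough to leave the β-benzyloxy ketone alone.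

6 to 3 and 4, through 5. The C1–C8a bond is cut. 4 holds all four ring A carbons and the C3 oxygen, and C8a is the position of 3 that lies between bromine and methoxy, its most acidic C–H. The forward step must generate 5 and use it cold before it loses LiBr, and the aryl group must enter 4 anti to the benzyloxy group so that the cis alcohol results.

3 to 1 and 2. The C6–phenyl bond is cut. 1 carries iodine and bromine, so the coupling can be chemoselective and does not depend on the statistical mono-coupling of a dibromide. The forward step must react at C–I only.

14 to 13 to 10, through 11 and 12. The O4–benzyl bond is cut, and then the pyranone ring is cut at O1–C2 and C3–C4 into two molecules of 10, so that each molecule of 13 consumes two molecules of 10 and loses one extra carboxyl carbon at C3 on the way. The gain is a heterocycle from one bulk chemical. The forward steps demand that the 6-chloro group survives hydrolysis and decarboxylation and that alkylation takes place at O4 of an ambident anion.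

## Other disconnections considered

Alternative 1: The cut runs through ring B at C8–C8a and C4a–C5. Ring A enters as the chiral bromo-enone A2, and a Diels–Alder reaction with the 1-methoxy-1-silyloxy diene A1, followed by loss of methanol and HBr, gives the phenol ester A3.
- In its favour: two C–C bonds and all of ring B form in one operation, one skeletal bond more than the chosen key step. The pattern of ring B (oxygen at C8, phenyl at C6, carbon at C5) follows from the polarisation of A1 and the position of bromine in A2, so no electrophilic substitution with a regiochemical question is needed. On these two points the alternative is the better plan.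
- On stereochemistry it is equal in principle, since C3 is carried in from A2 and no enantioselective step is needed at the key stage. A2 would, however, have to be made enantiopure in several steps, whereas the chosen plan takes achiral 4 from the bottle.
- Against it: A2 is a β-silyloxy enone that can aromatise by loss of silanol under the heating a sluggish diene needs. A1 is deactivated by its terminal ester, hindered at both ends, and has to add to a trisubstituted bromo-alkene. A3 offers at C5 only a methyl ester between the phenyl group and C4, and turning it into the 4-hydroxypyranone means a Claisen-type chain extension and cyclisation at a doubly ortho-substituted carbonyl in the presence of the C1 ketone and a free phenol.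
- Comparison: both plans rest on one well-understood bond-forming manifold. The likely count is four or more steps to A2, one to A1, the cycloaddition, three or four for the pyranone and the deprotection, about eleven or twelve against nine. The chosen plan brings the pyranone in complete by cross-coupling.

Alternative 2: The cut is C2–C3 inside ring A. A dinuclear zinc catalyst from Et2Zn and a ProPhenol ligand would enolise the acetyl group of the keto-aldehyde A4 and add it to the tethered aldehyde to give the bis-methyl ether A5.
- In its favour: A5 is only two ether cleavages away from 16, fewer steps after the key step than the chosen plan has, and on that point the alternative is better. All substituents of ring B are in place before the stereocentre exists, so no cross-coupling has to be run on a fragile chiral intermediate. Direct catalytic aldol additions of aryl methyl ketones are an established class and the six-membered closure is kinetically easy.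
- Against it: A4 is a pentasubstituted benzene with acetyl and formylmethyl groups on neighbouring carbons and needs a long linear construction. Its arylacetaldehyde is the more acidic carbonyl partner, so the catalyst may enolise the aldehyde and not the twisted, hindered acetyl group. The aldol is reversible and its product is the β-hydroxy ketone that dehydrates to a naphthol, so enantiopurity and material can both be lost under the zinc alkoxide conditions. The methyl ether on the pyranone would need forcing cleavage at the very end.
- Comparison: both plans use a chiral catalyst on a prochiral substrate. In the chosen plan the stereocentre arises in an irreversible sequence of C–C cleavage and reductive elimination, here in a reversible addition. Because of A4 the overall count is expected to be higher than nine.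

Alternative 3: The cut is C1–C2 and C3–C4. Irradiation of the o-tolualdehyde A6 at 365 nm with Ti(OiPr)4 and a TADDOL ligand would give the hydroxy-o-quinodimethane A7, which adds endo to the dioxinone A8 to give the all-cis cycloadduct A9.
- In its favour: two bonds and ring A form in one step, without halogen, organolithium or palladium, and under neutral conditions that cannot trigger base-induced elimination. On these points the alternative is the better plan. The 2-methoxy group of A6 is the kind of chelating group a titanium-controlled photoenolisation uses, so the diene half fits the method.
- Against it: A8 is an electron-rich β-alkoxy acrylate, a weak dienophile, and is itself photoreactive as an enone and thermally labile towards loss of acetone. It has no second carbonyl for two-point binding to titanium, so facial control is open. Of the three stereocentres formed only C3 is kept. Oxidation of the C1 carbinol, opening of the dioxanone and decarboxylation are needed to reach the hydroxy tetralone A10, the free alcohol that corresponds to 7, after which the same four steps for C5 and deprotection remain.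
- Comparison: structurally it solves the same ring A problem and converges on the same late intermediates. Mechanistically a pericyclic step replaces an organometallic one. The count is about twelve against nine.

Key step: step 3

## Route

Step 1
Reactants: 1 1-bromo-3-iodo-5-methoxybenzene; 2 phenylboronic acid
Product: 3 3-bromo-5-methoxy-1,1'-biphenyl
Conditions: Pd(PPh3)4 (2 mol %), Na2CO3 (2 M aq), toluene/EtOH, 60 °C
Reagents that add atoms: none
Why: Suzuki–Miyaura coupling; zerovalent palladium adds to C–I much faster than to C–Br at this temperature, so with one equivalent of 2 only the iodide should react and the bromide is kept for the key step.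

Step 2
Reactants: 3 3-bromo-5-methoxy-1,1'-biphenyl; 4 3-(benzyloxy)cyclobutan-1-one
Product: 6 cis-3-(benzyloxy)-1-(2-bromo-6-methoxy-4-phenylphenyl)cyclobutan-1-ol, via aryllithium 5 (not isolated)
Conditions: LiTMP (lithium 2,2,6,6-tetramethylpiperidide, from 2,2,6,6-tetramethylpiperidine and n-butyllithium), THF, −78 °C; then 4, −78 °C; aq NH4Cl at −78 °C
Reagents that add atoms: none
Why: Directed ortho-lithiation at the C–H flanked by bromine and methoxy, the most acidic site, followed by 1,2-addition to the strained and highly electrophilic cyclobutanone. The aryl group should enter the puckered ring anti to the 3-benzyloxy group, so hydroxyl and benzyloxy end up cis; the product is achiral (mirror plane through C1 and C3) and the minor trans isomer is to be removed by chromatography or crystallisation.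

Step 3
Reactants: 6 cis-3-(benzyloxy)-1-(2-bromo-6-methoxy-4-phenylphenyl)cyclobutan-1-ol
Product: 7 (S)-3-(benzyloxy)-8-methoxy-6-phenyl-3,4-dihydronaphthalen-1(2H)-one
Conditions: Pd(OAc)2 (5 mol %), BINAP (7.5 mol %) of the handedness that delivers (S)-7, Cs2CO3 (1.5 equiv), degassed toluene (0.02 M), 70 °C
Reagents that add atoms: none
Why: Zerovalent palladium, formed in the flask from Pd(OAc)2 and the phosphine, adds to the C4a–Br bond, Cs2CO3 exchanges bromide for the tertiary alkoxide, β-carbon elimination cleaves one C1–CH2 bond of the strained ring to give the C1 ketone and a primary alkyl(aryl)palladium species in a seven-membered palladacycle, and C(sp3)–C(sp2) reductive elimination forms C4–C4a and returns zerovalent palladium. The closest known reaction type is the palladium-catalysed enantioselective arylative ring opening of tert-cyclobutanols with aryl bromides by β-carbon elimination, which gives γ-arylated ketones; here bromide and cyclobutanol are in one molecule. Ring A is closed as a ring expansion from four to six members, by reductive elimination from the seven-membered palladacycle, and because bromine marks C4a no other ring size or regioisomer can form. C3 becomes a stereocentre at the C–C cleavage: the two ring bonds are enantiotopic, the palladium-bound BINAP selects between them, and cleavage of the bond to the pro-S methylene (the carbon that becomes C4) gives (S)-7; only the cis isomer of 6 is used, because the trans isomer would give the mirror-image ketone from the same bond selection. Ring strain makes cleavage of a ring bond much faster than β-aryl elimination, and the cis-chelating bisphosphine favours reductive elimination over β-hydride or β-benzyloxy elimination at the alkylpalladium stage. Since alkoxide and aryl group sit on the same metal, the four-centre transition state has to be reached from the C,O-chelate through a strained bicyclic geometry, so the reaction is run dilute and warm to keep intermolecular alkoxide transfer down. Solid Cs2CO3 in toluene is a weak enough base that the β-benzyloxy ketone should not lose benzyl alcohol by E1cB elimination.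

Step 4
Reactants: 7 (S)-3-(benzyloxy)-8-methoxy-6-phenyl-3,4-dihydronaphthalen-1(2H)-one
Product: 8 (S)-3-(benzyloxy)-5-bromo-8-methoxy-6-phenyl-3,4-dihydronaphthalen-1(2H)-one
Conditions: NBS (1.05 equiv), MeCN, 0 °C to rt, dark
Reagents that add atoms: N-bromosuccinimide, O=C1CCC(=O)N1Br
Why: Electrophilic aromatic bromination; C5 is para to the C8 methoxy group and meta to the C1 acyl group, while the only other free position, C7, is ortho to methoxy and screened by the O-methyl group, which is turned away from the peri carbonyl. Neutral, acid-free conditions in the dark should leave the position next to the ketone, the benzylic C4 and the benzyl ether untouched, and C3 is not involved.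

Step 5
Reactants: 8 (S)-3-(benzyloxy)-5-bromo-8-methoxy-6-phenyl-3,4-dihydronaphthalen-1(2H)-one
Product: 9 (S)-3-(benzyloxy)-8-methoxy-6-phenyl-5-(4,4,5,5-tetramethyl-1,3,2-dioxaborolan-2-yl)-3,4-dihydronaphthalen-1(2H)-one
Conditions: B2pin2 (1.5 equiv), Pd2(dba)3 (2 mol %), XPhos (8 mol %), KOAc (3 equiv), 1,4-dioxane, 90 °C
Reagents that add atoms: bis(pinacolato)diboron, CC1(C)OB(OC1(C)C)B1OC(C)(C)C(C)(C)O1
Why: Miyaura borylation; the bulky electron-rich biarylphosphine allows oxidative addition and transmetalation at a bromide flanked by phenyl and the C4 methylene. KOAc is too weak a base to enolise the ketone, so the β-benzyloxy group should stay in place.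

Step 6
Reactants: 10 malonyl dichloride (two molecules per molecule of product)
Product: 13 6-chloro-4-hydroxy-2H-pyran-2-one, via pyranone carbonyl chloride 11 (not isolated), via pyranone carboxylic acid 12 (not isolated)
Conditions: neat 10, 25 °C, several days (HCl vented); then H2O, 1,4-dioxane, 60 °C
Reagents that add atoms: malonyl dichloride (second molecule of 10), O=C(Cl)CC(=O)Cl; water (hydrolysis of 11 to 12), O
Why: Self-condensation of the acid chloride, which takes two molecules of 10: C-acylation of one molecule at its methylene by the other, then O-acylation by the chloro-enol, closes the lactone and gives 11 with loss of two HCl. Water then hydrolyses the 3-carbonyl chloride to the β-keto acid 12, which loses CO2 on warming, so the oxygen brought in by water is carried only by 12 and departs again in the CO2. The 6-chloro substituent, deactivated by the acidic 4-hydroxy group, should survive the aqueous stage.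

Step 7
Reactants: 13 6-chloro-4-hydroxy-2H-pyran-2-one
Product: 14 4-(benzyloxy)-6-chloro-2H-pyran-2-one
Conditions: BnOH, PPh3, DIAD, THF, 0 °C to rt
Reagents that add atoms: benzyl alcohol, OCc1ccccc1
Why: Mitsunobu alkylation; the acidic 4-hydroxypyranone is a good pronucleophile and should react at O4 with the alkoxyphosphonium ion, which avoids the C3- and O2-alkylation that benzyl halides and base can give. Benzyl is chosen over methyl so that the final deprotection needs nothing harsher than BCl3 at low temperature.

Step 8
Reactants: 9 (S)-3-(benzyloxy)-8-methoxy-6-phenyl-5-(4,4,5,5-tetramethyl-1,3,2-dioxaborolan-2-yl)-3,4-dihydronaphthalen-1(2H)-one; 14 4-(benzyloxy)-6-chloro-2H-pyran-2-one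
Product: 15 4-(benzyloxy)-6-[(7S)-7-(benzyloxy)-4-methoxy-5-oxo-2-phenyl-5,6,7,8-tetrahydronaphthalen-1-yl]-2H-pyran-2-one
Conditions: Pd(OAc)2 (5 mol %), SPhos (10 mol %), K3PO4 (3 equiv), toluene/H2O (10:1), 60 °C
Reagents that add atoms: none
Why: Suzuki–Miyaura coupling; the C6–Cl bond of the pyranone is a vinylogous acid chloride and adds readily to zerovalent palladium, and SPhos suits boronates with two ortho substituents. Phosphate base and moderate temperature are chosen to spare the chloropyranone from hydrolysis and the β-benzyloxy ketone from elimination; the new biaryl axis has ortho substituents on one ring only and is not expected to be configurationally stable.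

Step 9
Reactants: 15 4-(benzyloxy)-6-[(7S)-7-(benzyloxy)-4-methoxy-5-oxo-2-phenyl-5,6,7,8-tetrahydronaphthalen-1-yl]-2H-pyran-2-one
Product: 16 wailupemycin F (6-[(7S)-4,7-dihydroxy-5-oxo-2-phenyl-5,6,7,8-tetrahydronaphthalen-1-yl]-4-hydroxy-2H-pyran-2-one)
Conditions: BCl3 (8 equiv), pentamethylbenzene (6 equiv), CH2Cl2, −78 to 0 °C; MeOH quench at −78 °C
Reagents that add atoms: none
Why: Lewis-acid ether cleavage; the benzyl C–O bonds break at the benzylic carbon and pentamethylbenzene traps the benzyl cation, while the C8 methyl ether is removed by chloride attack on the methyl group of the boron chelate with the C1 carbonyl. No bond to C3 is broken, so the S configuration is retained, and the low temperature is meant to prevent dehydration of the new β-hydroxy ketone.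

## Compound list

1 | 1-bromo-3-iodo-5-methoxybenzene | COc1cc(Br)cc(I)c1 | starting material
2 | phenylboronic acid | OB(O)c1ccccc1 | starting material
3 | 3-bromo-5-methoxy-1,1'-biphenyl | COc1cc(Br)cc(-c2ccccc2)c1 | intermediate
4 | 3-(benzyloxy)cyclobutan-1-one | O=C1CC(OCc2ccccc2)C1 | starting material
5 | (2-bromo-6-methoxy-4-phenylphenyl)lithium | [Li]c1c(OC)cc(-c2ccccc2)cc1Br | intermediate
6 | cis-3-(benzyloxy)-1-(2-bromo-6-methoxy-4-phenylphenyl)cyclobutan-1-ol (hydroxy and benzyloxy on the same face; achiral) | O[C@@]1(c2c(OC)cc(-c3ccccc3)cc2Br)C[C@@H](OCc2ccccc2)C1 | intermediate
7 | (S)-3-(benzyloxy)-8-methoxy-6-phenyl-3,4-dihydronaphthalen-1(2H)-one | O=C1C[C@@H](OCc2ccccc2)Cc2c1c(OC)cc(-c1ccccc1)c2 | intermediate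
8 | (S)-3-(benzyloxy)-5-bromo-8-methoxy-6-phenyl-3,4-dihydronaphthalen-1(2H)-one | O=C1C[C@@H](OCc2ccccc2)Cc2c1c(OC)cc(-c1ccccc1)c2Br | intermediate
9 | (S)-3-(benzyloxy)-8-methoxy-6-phenyl-5-(4,4,5,5-tetramethyl-1,3,2-dioxaborolan-2-yl)-3,4-dihydronaphthalen-1(2H)-one | O=C1C[C@@H](OCc2ccccc2)Cc2c1c(OC)cc(-c1ccccc1)c2B1OC(C)(C)C(C)(C)O1 | intermediate
10 | malonyl dichloride | O=C(Cl)CC(=O)Cl | starting material
11 | 6-chloro-4-hydroxy-2-oxo-2H-pyran-3-carbonyl chloride | O=C(Cl)c1c(O)cc(Cl)oc1=O | intermediate
12 | 6-chloro-4-hydroxy-2-oxo-2H-pyran-3-carboxylic acid | OC(=O)c1c(O)cc(Cl)oc1=O | intermediate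
13 | 6-chloro-4-hydroxy-2H-pyran-2-one | O=c1cc(O)cc(Cl)o1 | intermediate
14 | 4-(benzyloxy)-6-chloro-2H-pyran-2-one | O=c1cc(OCc2ccccc2)cc(Cl)o1 | intermediate
15 | 4-(benzyloxy)-6-[(7S)-7-(benzyloxy)-4-methoxy-5-oxo-2-phenyl-5,6,7,8-tetrahydronaphthalen-1-yl]-2H-pyran-2-one | O=C1C[C@@H](OCc2ccccc2)Cc2c1c(OC)cc(-c1ccccc1)c2-c1cc(OCc2ccccc2)cc(=O)o1 | intermediate
16 | wailupemycin F (6-[(7S)-4,7-dihydroxy-5-oxo-2-phenyl-5,6,7,8-tetrahydronaphthalen-1-yl]-4-hydroxy-2H-pyran-2-one) | O=C1C[C@@H](O)Cc2c1c(O)cc(-c1ccccc1)c2-c1cc(O)cc(=O)o1 | target

## Step count and least certain steps

Total: 9 steps. Longest linear sequence: 7 steps (1, 2, 3, 4, 5, 8, 9 from compound 1); the pyranone branch (steps 6 and 7) joins at step 8.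

**Step 3 (key step).**
- What may go wrong: the chelated alkoxide is held away from the ring bonds, so the intramolecular β-carbon elimination may be slower than alkoxide transfer between two molecules, which leads to oligomerisation or to simple loss of bromine. The ligand may also discriminate poorly between the two enantiotopic bonds, and the product may lose benzyl alcohol and aromatise if the base is too active.
- Fallback: a chiral-pool construction of ring A that sets out from 5 and comes back at 7. Commercial (R)-4-hydroxydihydrofuran-2(3H)-one F1 is benzylated with benzyl 2,2,2-trichloroacetimidate and catalytic TfOH to (R)-4-(benzyloxy)dihydrofuran-2(3H)-one F2. Aryllithium 5, made as in step 2 and used in the presence of CeCl3 to suppress enolisation, opens F2 to (R)-3-(benzyloxy)-1-(2-bromo-6-methoxy-4-phenylphenyl)-4-hydroxybutan-1-one F3. Iodination with I2, PPh3 and imidazole gives (R)-3-(benzyloxy)-1-(2-bromo-6-methoxy-4-phenylphenyl)-4-iodobutan-1-one F4. A nickel-catalysed intramolecular reductive coupling of the aryl bromide with the alkyl iodide (NiBr2(dme), 4,4'-di-tert-butyl-2,2'-bipyridine, Mn powder, DMA) then forms C4–C4a and gives 7. C3 comes from the lactone and no bond to it is touched.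

**Step 2.**
- What may go wrong: 5 may lose LiBr to an aryne, or the halogen may migrate, before the ketone is added; proton transfer from 4 to the hindered aryllithium may compete with addition.
- Fallback: sets out from 3 and comes back at 6, and never lets the aryllithium accumulate. LiTMP is added to 3 in the presence of TMSCl at −78 °C to give (2-bromo-6-methoxy-4-phenylphenyl)trimethylsilane F5. Ipso-iododesilylation with ICl gives 3-bromo-4-iodo-5-methoxy-1,1'-biphenyl F6. Iodine–magnesium exchange with iPrMgCl·LiCl at −40 °C gives the thermally robust (2-bromo-6-methoxy-4-phenylphenyl)magnesium chloride F7, which is added to 4 with LaCl3·2LiCl to give 6.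

**Step 8.**
- What may go wrong: slow transmetalation of the doubly ortho-substituted boronate may allow protodeboronation; aqueous base may hydrolyse the chloropyranone or cause elimination next to the ketone.
- Fallback: a base-free Stille coupling that sets out from 8 and comes back at 15. Stannylation of 8 with Me3SnSnMe3 and Pd(PPh3)4 in toluene gives (S)-3-(benzyloxy)-8-methoxy-6-phenyl-5-(trimethylstannyl)-3,4-dihydronaphthalen-1(2H)-one F8. Coupling of F8 with 14 (Pd2(dba)3, AsPh3, CuI, DMF, 50 °C) gives 15.

**Step 9.**
- What may go wrong: ring A may dehydrate and aromatise under the Lewis acid; cleavage of the three ethers may stop part-way; benzyl cations that escape the scavenger may alkylate the electron-rich pyranone.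
- Fallback: a two-stage deprotection that sets out from 15 and comes back at 16. Hydrogenolysis of both benzyl ethers (H2, Pd(OH)2/C, EtOAc, rt) gives 4-hydroxy-6-[(7S)-7-hydroxy-4-methoxy-5-oxo-2-phenyl-5,6,7,8-tetrahydronaphthalen-1-yl]-2H-pyran-2-one F9. The chelated C8 methyl ether alone is then cleaved with a small excess of BCl3 in CH2Cl2 at −78 to −20 °C to give 16.

## Further compounds

F1 | step 3 | (R)-4-hydroxydihydrofuran-2(3H)-one (commercial starting material of the fallback) | O=C1C[C@@H](O)CO1
F2 | step 3 | (R)-4-(benzyloxy)dihydrofuran-2(3H)-one | O=C1C[C@@H](OCc2ccccc2)CO1
F3 | step 3 | (R)-3-(benzyloxy)-1-(2-bromo-6-methoxy-4-phenylphenyl)-4-hydroxybutan-1-one | O=C(c1c(OC)cc(-c2ccccc2)cc1Br)C[C@@H](OCc1ccccc1)CO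
F4 | step 3 | (R)-3-(benzyloxy)-1-(2-bromo-6-methoxy-4-phenylphenyl)-4-iodobutan-1-one | O=C(c1c(OC)cc(-c2ccccc2)cc1Br)C[C@@H](OCc1ccccc1)CI
F5 | step 2 | (2-bromo-6-methoxy-4-phenylphenyl)trimethylsilane | COc1cc(-c2ccccc2)cc(Br)c1[Si](C)(C)C
F6 | step 2 | 3-bromo-4-iodo-5-methoxy-1,1'-biphenyl | COc1cc(-c2ccccc2)cc(Br)c1I
F7 | step 2 | (2-bromo-6-methoxy-4-phenylphenyl)magnesium chloride | COc1cc(-c2ccccc2)cc(Br)c1[Mg]Cl
F8 | step 8 | (S)-3-(benzyloxy)-8-methoxy-6-phenyl-5-(trimethylstannyl)-3,4-dihydronaphthalen-1(2H)-one | O=C1C[C@@H](OCc2ccccc2)Cc2c1c(OC)cc(-c1ccccc1)c2[Sn](C)(C)C
F9 | step 9 | 4-hydroxy-6-[(7S)-7-hydroxy-4-methoxy-5-oxo-2-phenyl-5,6,7,8-tetrahydronaphthalen-1-yl]-2H-pyran-2-one | O=C1C[C@@H](O)Cc2c1c(OC)cc(-c1ccccc1)c2-c1cc(O)cc(=O)o1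
A1 | alternative 1 | methyl 5-[(tert-butyldimethylsilyl)oxy]-5-methoxy-3-phenylpenta-2,4-dienoate (mixture of double-bond isomers) | COC(=O)C=C(c1ccccc1)C=C(OC)O[Si](C)(C)C(C)(C)C
A2 | alternative 1 | (5S)-2-bromo-5-[(tert-butyldimethylsilyl)oxy]cyclohex-2-en-1-one | O=C1C[C@@H](O[Si](C)(C)C(C)(C)C)CC=C1Br
A3 | alternative 1 | methyl (7S)-7-[(tert-butyldimethylsilyl)oxy]-4-hydroxy-5-oxo-2-phenyl-5,6,7,8-tetrahydronaphthalene-1-carboxylate | O=C1C[C@@H](O[Si](C)(C)C(C)(C)C)Cc2c1c(O)cc(-c1ccccc1)c2C(=O)OC
A4 | alternative 2 | 2-[2-acetyl-3-methoxy-6-(4-methoxy-2-oxo-2H-pyran-6-yl)-5-phenylphenyl]acetaldehyde | CC(=O)c1c(OC)cc(-c2ccccc2)c(-c2cc(OC)cc(=O)o2)c1CC=O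
A5 | alternative 2 | 6-[(7S)-7-hydroxy-4-methoxy-5-oxo-2-phenyl-5,6,7,8-tetrahydronaphthalen-1-yl]-4-methoxy-2H-pyran-2-one | O=C1C[C@@H](O)Cc2c1c(OC)cc(-c1ccccc1)c2-c1cc(OC)cc(=O)o1
A6 | alternative 3 | 2-methoxy-6-methyl-4-phenylbenzaldehyde | O=Cc1c(OC)cc(-c2ccccc2)cc1C
A7 | alternative 3 | (Z)-(2-methoxy-6-methylidene-4-phenylcyclohexa-2,4-dien-1-ylidene)methanol, the hydroxy-o-quinodimethane with its hydroxyl turned towards the methoxy group and away from the exocyclic methylene | O/C=C1\C(OC)=CC(c2ccccc2)=CC1=C
A8 | alternative 3 | 2,2-dimethyl-4H-1,3-dioxin-4-one | CC1(C)OC=CC(=O)O1
A9 | alternative 3 | all-cis endo cycloadduct: 1-hydroxy-8-methoxy-6-phenyltetralin cis-fused at C2–C3 to a 2,2-dimethyl-1,3-dioxan-4-one (carbonyl on C2, ring oxygen on C3) | O[C@H]1[C@H]2C(=O)OC(C)(C)O[C@H]2Cc2cc(-c3ccccc3)cc(OC)c21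
A10 | alternative 3 | (S)-3-hydroxy-8-methoxy-6-phenyl-3,4-dihydronaphthalen-1(2H)-one | O=C1C[C@@H](O)Cc2c1c(OC)cc(-c1ccccc1)c2
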